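**Strategy.** Ring A (C1 ketone, C2 methyl-bearing carbon, C3 methoxy carbon, C4 CMe2, C5 ketone, C6 spiro carbon) is a twice-blocked cyclohexane-1,3,5-trione, so C6 lies between two carbonyls and C2 between C1 and C3. The route cuts C5–C6 and C1–C2: the lithium enolate of an enantiopure ring-B cyclohexene ester (ester carbon = C1) is C-acylated anti to its isopropyl neighbour by 2,2-dimethyl-3-oxopentanoyl chloride, and the ethyl-ketone enolate then attacks the ester in the same flask (Dieckmann), closing ring A and fixing the spiro centre in one operation. O-Methylation ends the synthesis; ring B comes from an organocatalytic Michael/aldol sequence.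

Key step: step 7

Remark: the ester-bearing carbon of 3–9 is drawn as the expected trans epimer; it is planarised in step 7, so its configuration is immaterial. Compound 15 is written as the triketo tautomer, although it should be largely enolised between C1 and C3.

**Step 1**
Reactants: 1 3-methylbutanal; 2 ethyl (E)-4-oxopent-2-enoate
Product: 3 ethyl (2R,3S)-3-formyl-4-methyl-2-(2-oxopropyl)pentanoate
Conditions: (R)-α,α-diphenylprolinol trimethylsilyl ether (10 mol %), PhCO2H (10 mol %), toluene, 0 °C to rt
Reagents that add atoms: none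
Why: Enamine-catalysed Michael addition in which the E-enamine of 1 should attack, on the face remote from the diphenyl(silyloxy)methyl group and through the usual synclinal transition state, the carbon of 2 that is β to the ketone (α to the ester), setting the isopropyl-bearing centre as S and giving the syn adduct.

**Step 2**
Reactants: 3 ethyl (2R,3S)-3-formyl-4-methyl-2-(2-oxopropyl)pentanoate
Product: 4 ethyl (1R,2R)-5-oxo-2-(propan-2-yl)cyclohex-3-ene-1-carboxylate
Conditions: TsOH·H2O (10 mol %), toluene, 80 °C
Reagents that add atoms: none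
Why: Acid-catalysed intramolecular aldol condensation (Robinson-type closure of a 5-oxo aldehyde) in which only the methyl-ketone enol and the aldehyde can give a six-membered ring, so the syn adduct should become the trans enone without touching the isopropyl-bearing centre.

**Step 3**
Reactants: 4 ethyl (1R,2R)-5-oxo-2-(propan-2-yl)cyclohex-3-ene-1-carboxylate
Product: 6 ethyl (1R,6S)-6-(propan-2-yl)-3-[(trifluoromethanesulfonyl)oxy]cyclohex-3-ene-1-carboxylate, via lithium enolate 5 (not isolated)
Conditions: LiBH(s-Bu)3, THF, −78 °C; then PhNTf2, −78 °C to rt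
Reagents that add atoms: N-phenylbis(trifluoromethanesulfonimide) O=S(=O)(N(c1ccccc1)S(=O)(=O)C(F)(F)F)C(F)(F)F
Why: Conjugate hydride reduction of the β-unsubstituted enone gives the enolate regiospecifically on the side of the former C=C, and O-triflation fixes that regiochemistry (reductive enolate trapping), the ester being inert at −78 °C.

**Step 4**
Reactants: 6 ethyl (1R,6S)-6-(propan-2-yl)-3-[(trifluoromethanesulfonyl)oxy]cyclohex-3-ene-1-carboxylate; 7 5-bromo-2-methylpent-2-ene
Product: 9 ethyl (1R,6S)-3-(4-methylpent-3-en-1-yl)-6-(propan-2-yl)cyclohex-3-ene-1-carboxylate, via Grignard reagent 8 (not isolated)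
Conditions: 7, Mg, THF, rt; then 6, Fe(acac)3 (5 mol %), THF/NMP, −30 °C
Reagents that add atoms: none
Why: Iron-catalysed Kumada-type coupling of an alkenyl triflate with a primary alkyl Grignard reagent is fast at low temperature, tolerates esters and β-hydrogens, and should place the homoprenyl chain exactly at the triflate carbon.

**Step 5**
Reactants: 10 2-methylpropanoic acid; 11 propanoyl chloride
Product: 12 2,2-dimethyl-3-oxopentanoic acid
Conditions: LiN(i-Pr)2 (2.2 equiv), THF, 0 °C to rt; then 11, −78 °C; cold aq HCl
Reagents that add atoms: none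
Why: C-Acylation of a carboxylic acid dianion by an acid chloride gives the β-keto acid directly, and the α,α-dimethyl product should survive a cold work-up without decarboxylation.

**Step 6**
Reactants: 12 2,2-dimethyl-3-oxopentanoic acid
Product: 13 2,2-dimethyl-3-oxopentanoyl chloride
Conditions: (COCl)2, DMF (cat.), CH2Cl2, 0 °C to rt
Reagents that add atoms: oxalyl chloride O=C(Cl)C(Cl)=O
Why: Vilsmeier-type activation converts the acid to the acid chloride without heating, and the quaternary α-carbon excludes ketene formation and enolisation toward the acyl group.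

**Step 7**
Reactants: 9 ethyl (1R,6S)-3-(4-methylpent-3-en-1-yl)-6-(propan-2-yl)cyclohex-3-ene-1-carboxylate; 13 2,2-dimethyl-3-oxopentanoyl chloride
Product: 15 (6R,11S)-2,4,4-trimethyl-8-(4-methylpent-3-en-1-yl)-11-(propan-2-yl)spiro[5.5]undec-8-ene-1,3,5-trione, via β-keto ester 14 (not isolated)
Conditions: LiN(i-Pr)2, THF, −78 °C; 13, −78 °C; then LiN(SiMe3)2 (2.5 equiv), −78 °C to rt; aq HCl
Reagents that add atoms: none
Why: LiN(i-Pr)2 converts 9 into its exocyclic ester enolate at C6, where allylic 1,3-strain pushes the neighbouring isopropyl group pseudo-axial, so C6 should attack 13 on the opposite ring face (crossed Claisen C-acylation) and give 14 with the C5 acyl group trans and the ester carbon C1 cis to isopropyl, which is the spiro configuration of the target. LiN(SiMe3)2 then deprotonates the only acidic position left in 14, the CH2 of the ethyl ketone (C2, since C4 and C6 are quaternary), and this enolate attacks the C1 ester in a Dieckmann condensation (6-exo-trig, ethoxide leaves), forming the C1–C2 bond that closes ring A. The closest known reaction type is the base-mediated Claisen cyclisation of 2,2-disubstituted 3,5-dioxo esters to syncarpic-acid-type cyclohexane-1,3,5-triones, here run in tandem with the acylation that makes the substrate. The only stereocentre created is the quaternary spiro carbon C6, controlled by the adjacent isopropyl-bearing carbon of ring B, while C2 ends in an enolisable position and needs no control. The step needs C- over O-acylation and C- over O-cyclisation: the lithium counter-ion in THF at −78 °C favours the former, and any enol lactone from O-cyclisation should be reopened by ethoxide and funnelled to the stabilised C1–C2–C3 diketonate, which makes the closure irreversible. The gem-dimethyl group at C4 and the quaternary C6 hold the chain folded and so favour the closure.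

**Step 8**
Reactants: 15 (6R,11S)-2,4,4-trimethyl-8-(4-methylpent-3-en-1-yl)-11-(propan-2-yl)spiro[5.5]undec-8-ene-1,3,5-trione
Product: 16 (6R,11S)-3-methoxy-2,4,4-trimethyl-8-(4-methylpent-3-en-1-yl)-11-(propan-2-yl)spiro[5.5]undeca-2,8-diene-1,5-dione
Conditions: HC(OMe)3, MeOH, TsOH·H2O (cat.), rt to 40 °C
Reagents that add atoms: trimethyl orthoformate COC(OC)OC
Why: Acid-catalysed enol etherification of the cyclic 2-methyl-1,3-diketone under equilibrating conditions, in which the C5 ketone between two quaternary carbons is inert and C1, flanked by the spiro carbon and its cis isopropyl neighbour, is expected to be more shielded than C3, so the 3-methoxy isomer should predominate.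

**Compound list**
1 | 3-methylbutanal | CC(C)CC=O | starting material
2 | ethyl (E)-4-oxopent-2-enoate | CCOC(=O)/C=C/C(C)=O | starting material
3 | ethyl (2R,3S)-3-formyl-4-methyl-2-(2-oxopropyl)pentanoate | CCOC(=O)[C@H](CC(C)=O)[C@@H](C=O)C(C)C | intermediate
4 | ethyl (1R,2R)-5-oxo-2-(propan-2-yl)cyclohex-3-ene-1-carboxylate (trans) | CCOC(=O)[C@@H]1CC(=O)C=C[C@H]1C(C)C | intermediate
5 | ethyl (1R,6S)-3-(lithiooxy)-6-(propan-2-yl)cyclohex-3-ene-1-carboxylate (lithium enolate, not isolated) | CCOC(=O)[C@@H]1CC(O[Li])=CC[C@H]1C(C)C | intermediate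
6 | ethyl (1R,6S)-6-(propan-2-yl)-3-[(trifluoromethanesulfonyl)oxy]cyclohex-3-ene-1-carboxylate | CCOC(=O)[C@@H]1CC(OS(=O)(=O)C(F)(F)F)=CC[C@H]1C(C)C | intermediate
7 | 5-bromo-2-methylpent-2-ene | CC(C)=CCCBr | starting material
8 | (4-methylpent-3-en-1-yl)magnesium bromide (not isolated) | CC(C)=CCC[Mg]Br | intermediate
9 | ethyl (1R,6S)-3-(4-methylpent-3-en-1-yl)-6-(propan-2-yl)cyclohex-3-ene-1-carboxylate | CCOC(=O)[C@@H]1CC(CCC=C(C)C)=CC[C@H]1C(C)C | intermediate
10 | 2-methylpropanoic acid | CC(C)C(=O)O | starting material
11 | propanoyl chloride | CCC(=O)Cl | starting material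
12 | 2,2-dimethyl-3-oxopentanoic acid | CCC(=O)C(C)(C)C(=O)O | intermediate
13 | 2,2-dimethyl-3-oxopentanoyl chloride | CCC(=O)C(C)(C)C(=O)Cl | intermediate
14 | ethyl (1S,6S)-1-(2,2-dimethyl-3-oxopentanoyl)-3-(4-methylpent-3-en-1-yl)-6-(propan-2-yl)cyclohex-3-ene-1-carboxylate (not isolated) | CCOC(=O)[C@]1(CC(CCC=C(C)C)=CC[C@H]1C(C)C)C(=O)C(C)(C)C(=O)CC | intermediate
15 | (6R,11S)-2,4,4-trimethyl-8-(4-methylpent-3-en-1-yl)-11-(propan-2-yl)spiro[5.5]undec-8-ene-1,3,5-trione | CC1C(=O)[C@]2(CC(CCC=C(C)C)=CC[C@H]2C(C)C)C(=O)C(C)(C)C1=O | intermediate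
16 | (6R,11S)-3-methoxy-2,4,4-trimethyl-8-(4-methylpent-3-en-1-yl)-11-(propan-2-yl)spiro[5.5]undeca-2,8-diene-1,5-dione | COC1=C(C)C(=O)[C@]2(CC(CCC=C(C)C)=CC[C@H]2C(C)C)C(=O)C1(C)C | target

**Step count.** Total steps: 8. Longest linear sequence: 6 (steps 1, 2, 3, 4, 7, 8).

**Steps most likely to fail**

Step 7. The hindered ester enolate may be acylated on oxygen, or may transfer a proton to the ketone of 13, instead of forming the C5–C6 bond. The fallback sets out from 9 and 13 and returns at 14. Acid chloride 13 would be reduced with LiAlH(Ot-Bu)3 in THF at −78 °C to 2,2-dimethyl-3-oxopentanal F1. The lithium enolate of 9 should add to this aldehyde at −78 °C, again anti to the isopropyl group, to give ethyl (1S,6S)-1-(1-hydroxy-2,2-dimethyl-3-oxopentyl)-3-(4-methylpent-3-en-1-yl)-6-(propan-2-yl)cyclohex-3-ene-1-carboxylate F2 as a mixture of carbinol epimers. Oxidation with the periodinane DMP in CH2Cl2 would give 14, which is then cyclised with LiN(SiMe3)2 exactly as in the second half of step 7.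

Step 8. Methanol may also enter at C1, so the two ends of the diketone are not differentiated well enough. The fallback sets out from 9 and returns at 16, and it marks C1 with nitrogen before the ring is closed. Ester 9 would be converted with Me2AlNH2 (from AlMe3 and NH4Cl, xylene, reflux) into (1R,6S)-3-(4-methylpent-3-en-1-yl)-6-(propan-2-yl)cyclohex-3-ene-1-carbonitrile F3. Deprotonation with LiN(i-Pr)2 and acylation with 13, anti to isopropyl, should give (1R,6S)-1-(2,2-dimethyl-3-oxopentanoyl)-3-(4-methylpent-3-en-1-yl)-6-(propan-2-yl)cyclohex-3-ene-1-carbonitrile F4. KOt-Bu in THF would then close ring A by Thorpe–Ziegler attack of the C2 enolate on the nitrile carbon C1, giving (6R,11S)-1-amino-2,4,4-trimethyl-8-(4-methylpent-3-en-1-yl)-11-(propan-2-yl)spiro[5.5]undeca-1,8-diene-3,5-dione F5. O-Methylation of this vinylogous amide at the C3 oxygen with MeOTf, followed by mild aqueous acid hydrolysis of the iminium carbon C1, should deliver 16 with no regiochemical ambiguity.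

Step 1. The enamine may add slowly, or at the carbon α to the ketone, and the aldehyde product may lose enantiopurity by enolisation. The fallback sets out from 2 and returns at 9 by a ketone-directed Diels–Alder reaction. β-Myrcene (commercial) and 2 would be combined with a chiral cationic oxazaborolidine Lewis acid (from α,α-diphenylprolinol, o-tolylboronic acid and HNTf2) in CH2Cl2 at −78 to −20 °C. Coordination at the ketone should direct the CH2 terminus next to the substituted diene carbon to the ester-bearing carbon and give ethyl (1R,6R)-6-acetyl-3-(4-methylpent-3-en-1-yl)cyclohex-3-ene-1-carboxylate F6. The sense of induction of this catalyst on 2 is not assigned here, so the catalyst antipode that gives F6 as drawn would have to be fixed by correlation with 9. Wittig methylenation (Ph3P=CH2, THF, 0 °C) would give ethyl (1R,6R)-3-(4-methylpent-3-en-1-yl)-6-(prop-1-en-2-yl)cyclohex-3-ene-1-carboxylate F7. Selective hydrogenation of the 1,1-disubstituted alkene with RhCl(PPh3)3 under H2 (1 atm) in toluene should then give 9.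

**Further compounds**
F1 | step 7 | 2,2-dimethyl-3-oxopentanal | CCC(=O)C(C)(C)C=O
F2 | step 7 | ethyl (1S,6S)-1-(1-hydroxy-2,2-dimethyl-3-oxopentyl)-3-(4-methylpent-3-en-1-yl)-6-(propan-2-yl)cyclohex-3-ene-1-carboxylate | CCOC(=O)[C@]1(CC(CCC=C(C)C)=CC[C@H]1C(C)C)C(O)C(C)(C)C(=O)CC
F3 | step 8 | (1R,6S)-3-(4-methylpent-3-en-1-yl)-6-(propan-2-yl)cyclohex-3-ene-1-carbonitrile | N#C[C@@H]1CC(CCC=C(C)C)=CC[C@H]1C(C)C
F4 | step 8 | (1R,6S)-1-(2,2-dimethyl-3-oxopentanoyl)-3-(4-methylpent-3-en-1-yl)-6-(propan-2-yl)cyclohex-3-ene-1-carbonitrile | N#C[C@]1(CC(CCC=C(C)C)=CC[C@H]1C(C)C)C(=O)C(C)(C)C(=O)CC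
F5 | step 8 | (6R,11S)-1-amino-2,4,4-trimethyl-8-(4-methylpent-3-en-1-yl)-11-(propan-2-yl)spiro[5.5]undeca-1,8-diene-3,5-dione | CC1=C(N)[C@]2(CC(CCC=C(C)C)=CC[C@H]2C(C)C)C(=O)C(C)(C)C1=O
F6 | step 1 | ethyl (1R,6R)-6-acetyl-3-(4-methylpent-3-en-1-yl)cyclohex-3-ene-1-carboxylate | CCOC(=O)[C@@H]1CC(CCC=C(C)C)=CC[C@H]1C(C)=O
F7 | step 1 | ethyl (1R,6R)-3-(4-methylpent-3-en-1-yl)-6-(prop-1-en-2-yl)cyclohex-3-ene-1-carboxylate | CCOC(=O)[C@@H]1CC(CCC=C(C)C)=CC[C@H]1C(C)=C
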